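All runs are calculated for an exercise; noise was put on by code.

I began from one living end: at each moment it took up free monomer and, by the return step, gave monomer in chains back as free monomer.

all flasks: free monomer 0.30 M; initiator 1 mol%
- ochre: impurity 0.21 mM; run made earlier
- teal: impurity 0.46 mM; run made earlier
- flask: impurity 0.31 mM; time 2.5 h

- ochre (time / h: monomer in chains / %, free monomer / %): 0.167: 18.6, 83.6; 0.500: 48.9, 51.1; 0.833: 53.3, 43.0; 1.33: 55.9, 41.4; 2.00: 53.1, 43.1; 2.50: 56.1, 43.6; 3.00: 51.5, 41.6
- teal (time / h: monomer in chains / %, free monomer / %): 0.417: 40.4, 57.0; 0.833: 55.2, 44.7; 1.33: 56.2, 43.7; 1.50: 56.4, 41.7; 2.00: 54.3, 41.3; 2.50: 52.7, 41.0; 3.00: 54.2, 42.8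

(standard deviation of a reading: 1 percentage point)

- average number of monomer units in a chain (chains begun, living or dead) at 2.5 h
- part of the free monomer that has reacted at 2.5 h

- the average divides the monomer in chains by the number of chains begun, living and dead together
- reactions considered so far: free monomer + initiator -> living end + monomer in chains; 2 initiator -> spent initiator A; initiator + impurity -> spent initiator B; monomer in chains + living end -> free monomer + living end; free monomer -> uncatalysed product; free monomer + living end -> monomer in chains + living end
- the earlier runs do not show the number of chains; that part of a forecast is a guess

With growth as the one step, free monomer should have run towards zero, yet in ochre and teal it stopped. So I added the return step. Growth per end weakens as free monomer falls, and I took return per end as steady, so the two meet at one level, and the number of ends, standing in both rates, drops out of the comparison.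

The readings agreed. Teal held twice the impurity of ochre, yet from 2.00 h on its free monomer averaged 41.7 % against 42.8 % in ochre, with a scatter of 1 percentage point per reading. Their mean, 42.2 %, is what I carried: the part of the charge of free monomer left free when growth and return balance, the floor fraction, the field's equilibrium monomer concentration taken on the charge. The flask's impurity lay between those of the two runs, so I took c as 57.8 %.

Then came the rest. Monomer in chains averaged 53.7 % over those late readings of both runs, so I read 4.12 % of the charge as missing, and with free monomer held at the floor, I expected the monomer in chains to pay for that slow drift. Impurity could take 10.3 % of the flask's initiator. Dividing that monomer in chains by the initiator left after the impurity gave dp 59.8, which counts each such initiator as a chain, so I held it as a low estimate.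

The forecast gave dp 75 and c 58 %, and warned: “The runs do not show chain number, so this range is wide.”

The flask gave dp 82.7 and c 58.4 %.

    free monomer + initiator → living end + monomer in chains (k = 0.00465 M⁻¹ s⁻¹)
    2 initiator → spent initiator A (k = 0.183 M⁻¹ s⁻¹)
    initiator + impurity → spent initiator B (k = 272 M⁻¹ s⁻¹)
    monomer in chains + living end → free monomer + living end, rate k4*[living end] as long as [monomer in chains] is above zero (k = 0.0950 s⁻¹)
    free monomer → uncatalysed product (k = 8.66 × 10⁻⁶ s⁻¹)
    free monomer + living end → monomer in chains + living end, rate k6*[living end]*[free monomer] (k = 0.756 M⁻¹ s⁻¹)

In the flask, free monomer stood at 41.6 % of its charge at 2.50 h, beside the floor fraction of 42.2 %. I carried the same level to a second flask, like this one but charged with 0.18 M of free monomer, so the floor fraction became 70.4 % of that smaller charge and c became 29.6 %. That second flask ended with free monomer at 69.1 % of its charge and c at 30.9 %.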